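A formation constant of 2.25 h⁻¹ stood in the first dusk reading, 43% open intermediate at 0.250 h. This assumed that starting material goes first-order, which was my assumption throughout.

| flask | starting material | partner | temperature | remark | time |
|---|---|---|---|---|---|
| autumn | 1.1 M | 2 equiv | 38 °C | run made earlier |  |
| dusk | 0.80 M | 3 equiv | 54 °C | run made earlier |  |
| north-east | 0.80 M | 2.00 equiv | 30 °C |  | 6.0 h |
| west | 0.80 M | 2.00 equiv | 60 °C |  | 6.0 h |

| run | time / h | open intermediate / % | target / % |
|---|---|---|---|
| autumn | 0.500 | 13 | 0 |
| autumn | 1.33 | 38 | 4 |
| autumn | 3.00 | 59 | 0 |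
| autumn | 8.00 | 64 | 16 |
| dusk | 0.250 | 43 | 0 |
| dusk | 0.833 | 68 | 12 |
| dusk | 1.50 | 60 | 19 |
| dusk | 2.50 | 43 | 31 |

(readings scatter by 2 percentage points)

- which flask leads in amount of open intermediate, in percent of the starting material charged ("all alike" within 1.5 percentage points) (north-east / west / all alike)
- how much open intermediate is there at the end, in percent of the starting material charged: north-east
- how much open intermediate is there at the end, in percent of the starting material charged: west



I took conversion as open intermediate plus target. The first three autumn readings then averaged 0.328 h⁻¹.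

At the bench, rates double every 10 °C. Here the ratio of the two constants was 6.86 across 16.0 K. I kept that reading as the doubling interval, the rise in temperature that doubles the constant: 5.77 K.

For north-east:

k = 0.126 h⁻¹

n = k·t = 0.753

conversion = 52.9%

I put that answer back in. Autumn's reading at 3.00 h has the nearest n, 0.984, and there open intermediate was 94.1% of the conversion. So north-east should hold 49.8%.

The border is n. In west it is 27.8, far beyond north-east, so there the interval gives complete conversion and nothing about the end. For west I used loss instead. The highest dusk reading, 68%, served as the peak, and the last two dusk readings gave a fall of 0.333 h⁻¹. I had one such rate, so I left it unchanged, which gave 12.2%. North-east leads.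

The forecast also named north-east, but gave 38% and 5%, both below mine; for north-east it reckoned “conversion at 6 h is about 40%”.

North-east held 54.0% and west 19.5%, so north-east led.

    starting material → open intermediate (k = 0.0680 min⁻¹, Ea = 94.0 kJ mol⁻¹)
    target ⇌ isomer of the product (K = 2.20, k = 0.0250 min⁻¹, Ea = 100 kJ mol⁻¹, ΔH = −10.0 kJ mol⁻¹)
    starting material + target → side product (k = 0.0350 L mol⁻¹ min⁻¹, Ea = 61.0 kJ mol⁻¹)
    2 open intermediate → homo product (k = 0.00120 L mol⁻¹ min⁻¹, Ea = 83.0 kJ mol⁻¹)
    partner → second intermediate (k = 0.0110 min⁻¹, Ea = 102 kJ mol⁻¹)
    open intermediate + second intermediate → target (k = 0.0290 L mol⁻¹ min⁻¹, Ea = 64.0 kJ mol⁻¹)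
    partner → decomposed reagent (k = 0.0190 min⁻¹, Ea = 94.0 kJ mol⁻¹)
    (constants at 60 °C)

North-east had converted 57.7%, against my 52.9%. In west, partner stood at 0.452% of its charge at 3.00 h. I then put the interval of 5.77 K to a repeat of west at 35 °C, where k is 0.229 h⁻¹, which leaves 25.3% of the starting material. That flask held 20.2% at 6.00 h.

The runs are calculated for an exercise, noise included.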